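**Retrosynthetic overview**
1. Target ⇒ C4′-dioxolane-protected C1 aldehyde (last operation: aldehyde → acid, then ketal off) plus, across the C8′–O ester bond, the (S)-monomethyl ester of 3-hydroxy-3-methylglutaric acid (Reformatsky diester, enzymatic desymmetrisation).
2. C1′–C5 bond ⇒ chelation-controlled addition of the dilithiated C6 (Z)-enynol to the C1′ ketone of a β-keto ester; one hydride step then turns the alkyne into the (E)-alkene and CO2Me into C8′H2OH.
3. C4′=O ⇒ γ-C–H oxidation of the cyclohexenone, then selective dioxolane formation.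
4. Key disconnection at C6′: the cyclohexenone with its quaternary centre ⇒ enantioselective one-carbon ring expansion (1,2-shift of the saturated α′-carbon) of 2-methylcyclopent-2-en-1-one with methyl 2-diazopropanoate (from alanine methyl ester).
5. Ring order: the only carbocycle is made in step 2 by enlarging a purchased five-membered ring to the six-membered ring; the dioxolane is a temporary ring (on in step 4, off in step 11).

Assumption: pig liver esterase converts diester 15 into the (S)-half ester 16, as described for this substrate; primed locants follow abscisic acid numbering (C1′ carbinol, C6′ quaternary carbon, C8′ its CH2O carbon, side chain C1–C5).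

**Route**

Step 1
Reactants: 1 L-alanine methyl ester hydrochloride
Product: 2 methyl 2-diazopropanoate
Conditions: isoamyl nitrite (1.2 equiv), Et3N (1.0 equiv), AcOH (0.2 equiv), CHCl3, reflux, 30 min
Reagents that add atoms: isoamyl nitrite, CC(C)CCON=O
Why: Diazotisation of a primary α-amino ester by an alkyl nitrite (N-nitrosation, dehydration, loss of the α-proton) gives the acceptor-stabilised diazo ester, the stereocentre of 1 being intentionally erased.

Step 2
Reactants: 2 methyl 2-diazopropanoate; 3 2-methylcyclopent-2-en-1-one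
Product: 4 methyl (1R)-1,3-dimethyl-2-oxocyclohex-3-ene-1-carboxylate
Conditions: Sc(OTf)3 (5 mol %), C2-symmetric 1,1′-(propane-1,3-diyl)bis[2-{[2,6-di(propan-2-yl)phenyl]carbamoyl}piperidine 1-oxide] (6 mol %; whichever enantiomer gives (R)-4), 4 Å MS, CH2Cl2, −30 → 0 °C, 2 (1.3 equiv) added over 6 h
Reagents that add atoms: none
Why: Proposed new method: the chiral scandium complex binds the enone carbonyl of 3 and shields one face of the incoming diazo carbon of 2, so that 1,2-addition gives a diazonium alkoxide of defined configuration at the former diazo carbon, which collapses by anti-periplanar 1,2-shift of the saturated α′-carbon with invertive loss of N2 (the alkenyl carbon being the poorer migrating group) to the ring-expanded β-keto ester with the (R) quaternary centre; the closest known reaction type is the Lewis acid-catalysed enantioselective Tiffeneau–Demjanov-type homologation of saturated cycloalkanones and aryl ketones with α-alkyl-α-diazoesters, taken together with the saturated-side homologation of cycloalkenones by ethyl diazoacetate, and the two have not been combined on a 2-substituted cycloalkenone.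

Step 3
Reactants: 4 methyl (1R)-1,3-dimethyl-2-oxocyclohex-3-ene-1-carboxylate
Product: 5 methyl (1R)-1,3-dimethyl-2,5-dioxocyclohex-3-ene-1-carboxylate
Conditions: Rh2(cap)4 (dirhodium tetrakis(caprolactamate), 1 mol %), t-BuOOH (70% aq., 6 equiv), K2CO3 (0.5 equiv), CH2Cl2, rt → 40 °C
Reagents that add atoms: tert-butyl hydroperoxide, CC(C)(C)OO
Why: Radical allylic C–H oxidation of an enone to an enedione: tert-butylperoxyl radicals generated by the dirhodium carboxamidate abstract the only secondary allylic (γ) hydrogen at C5 and the resulting peroxide collapses to the ketone, while the quaternary stereocentre cannot epimerise.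

Step 4
Reactants: 5 methyl (1R)-1,3-dimethyl-2,5-dioxocyclohex-3-ene-1-carboxylate
Product: 6 methyl (7R)-7,9-dimethyl-8-oxo-1,4-dioxaspiro[4.5]dec-9-ene-7-carboxylate
Conditions: HOCH2CH2OH (1.5 equiv), p-toluenesulfonic acid monohydrate (5 mol %), benzene, reflux, Dean–Stark
Reagents that add atoms: ethylene glycol, OCCO
Why: Acid-catalysed ketalisation with azeotropic water removal occurs only at the C5 carbonyl because the C2 carbonyl is flanked by the quaternary carbon and the methyl-bearing alkene carbon, as in the selective mono-ketalisation of 2,6,6-trimethylcyclohex-2-ene-1,4-dione.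

Step 5
Reactants: 6 methyl (7R)-7,9-dimethyl-8-oxo-1,4-dioxaspiro[4.5]dec-9-ene-7-carboxylate; 7 (2Z)-3-methylpent-2-en-4-yn-1-ol
Product: 9 methyl (7R,8S)-8-hydroxy-8-[(3Z)-5-hydroxy-3-methylpent-3-en-1-yn-1-yl]-7,9-dimethyl-1,4-dioxaspiro[4.5]dec-9-ene-7-carboxylate, via dilithio enynolate 8 (not isolated)
Conditions: 7 (2.2 equiv), n-BuLi (4.4 equiv), THF, −78 → 0 °C; then added to 6 pre-stirred with anhydrous CeCl3 (2.5 equiv) in THF, −78 °C, 2 h; AcOH/THF quench at −78 °C
Reagents that add atoms: none
Why: Chelation-controlled 1,2-addition of an alkynyl lithium/cerium reagent to a β-keto ester: cerium bridges the ketone and ester carbonyls, which holds the ester in the carbonyl plane and the C7 methyl pseudo-axial, so the acetylide enters anti to that methyl (cis to the ester carbon) and sets the tertiary carbinol as (8S), the relative configuration of the target.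

Step 6
Reactants: 9 methyl (7R,8S)-8-hydroxy-8-[(3Z)-5-hydroxy-3-methylpent-3-en-1-yn-1-yl]-7,9-dimethyl-1,4-dioxaspiro[4.5]dec-9-ene-7-carboxylate
Product: 10 (2Z,4E)-5-[(7S,8R)-8-hydroxy-7-(hydroxymethyl)-7,9-dimethyl-1,4-dioxaspiro[4.5]dec-9-en-8-yl]-3-methylpenta-2,4-dien-1-ol
Conditions: LiAlH4 (5 equiv), THF, 0 °C → rt, 4 h; H2O, 15% aq. NaOH, H2O
Reagents that add atoms: none
Why: Aluminium hydride reduction does two jobs, ester to primary alcohol and alkoxide-directed trans-hydroalumination of the propargylic alkyne giving the (4E)-alkene on protonolysis, without touching the (2Z)-alkene, the ketal or either stereocentre (the descriptors change to 7S,8R only through substituent priorities).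

Step 7
Reactants: 10 (2Z,4E)-5-[(7S,8R)-8-hydroxy-7-(hydroxymethyl)-7,9-dimethyl-1,4-dioxaspiro[4.5]dec-9-en-8-yl]-3-methylpenta-2,4-dien-1-ol
Product: 11 (2Z,4E)-5-[(7S,8R)-8-hydroxy-7-(hydroxymethyl)-7,9-dimethyl-1,4-dioxaspiro[4.5]dec-9-en-8-yl]-3-methylpenta-2,4-dienal
Conditions: MnO2 (activated, 20 equiv), CH2Cl2, rt, dark, 2 h
Reagents that add atoms: none
Why: Chemoselective allylic oxidation: MnO2 oxidises only the allylic primary alcohol to the (2Z,4E)-dienal and leaves the neopentyl primary and the tertiary hydroxyl untouched.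

Step 8
Reactants: 12 methyl acetoacetate; 13 methyl bromoacetate
Product: 15 dimethyl 3-hydroxy-3-methylpentanedioate, via bromozinc ester enolate 14 (not isolated)
Conditions: Zn dust (TMSCl-activated, 1.5 equiv), THF, reflux, 2 h; cold 1 M HCl work-up
Reagents that add atoms: none
Why: Reformatsky reaction: the weakly basic zinc enolate adds to the ketone carbonyl of the β-keto ester in competition with its enolisation and gives the prochiral tertiary carbinol diester.

Step 9
Reactants: 15 dimethyl 3-hydroxy-3-methylpentanedioate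
Product: 16 (3S)-3-hydroxy-5-methoxy-3-methyl-5-oxopentanoic acid
Conditions: pig liver esterase (PLE), 0.1 M phosphate buffer pH 7.5, 25 °C, pH-stat with 1 M NaOH (1.0 equiv); then HCl to pH 2, EtOAc
Reagents that add atoms: water, O
Why: Enzymatic desymmetrisation: the esterase hydrolyses one of the two enantiotopic methyl ester arms, which makes C3 a stereocentre of (S) configuration.

Step 10
Reactants: 11 (2Z,4E)-5-[(7S,8R)-8-hydroxy-7-(hydroxymethyl)-7,9-dimethyl-1,4-dioxaspiro[4.5]dec-9-en-8-yl]-3-methylpenta-2,4-dienal; 16 (3S)-3-hydroxy-5-methoxy-3-methyl-5-oxopentanoic acid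
Product: 17 1-{[(7S,8R)-8-hydroxy-7,9-dimethyl-8-[(1E,3Z)-3-methyl-5-oxopenta-1,3-dien-1-yl]-1,4-dioxaspiro[4.5]dec-9-en-7-yl]methyl} 5-methyl (3R)-3-hydroxy-3-methylpentanedioate
Conditions: DCC (1.3 equiv), 4-(dimethylamino)pyridine (0.2 equiv), CH2Cl2, 0 °C → rt, dark
Reagents that add atoms: none
Why: Steglich esterification acylates the only primary hydroxyl, the two tertiary hydroxyls being inert under carbodiimide conditions, and joins the two stereodefined halves without touching a stereocentre (C3 of the glutarate becomes R only by priority change).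

Step 11
Reactants: 17 1-{[(7S,8R)-8-hydroxy-7,9-dimethyl-8-[(1E,3Z)-3-methyl-5-oxopenta-1,3-dien-1-yl]-1,4-dioxaspiro[4.5]dec-9-en-7-yl]methyl} 5-methyl (3R)-3-hydroxy-3-methylpentanedioate
Product: 19 (2Z,4E)-5-[(1R,6S)-1-hydroxy-6-({[(3R)-3-hydroxy-5-methoxy-3-methyl-5-oxopentanoyl]oxy}methyl)-2,6-dimethyl-4-oxocyclohex-2-en-1-yl]-3-methylpenta-2,4-dienoic acid, via ketal acid 18 (not isolated)
Conditions: NaClO2 (3 equiv), NaH2PO4 (3 equiv), 2-methyl-2-butene (10 equiv), t-BuOH/H2O, 0 °C → rt; then 1 M HCl, THF, rt, 2 h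
Reagents that add atoms: sodium chlorite, [Na+].[O-]Cl=O; water, O
Why: Pinnick oxidation converts the enal into the acid without alkene isomerisation (2-methyl-2-butene traps HOCl), and dilute acid then hydrolyses the dioxolane to the enone, which cannot undergo oxa-Michael closure from C8′ because that oxygen is already acylated.

**Compound list**
1 | L-alanine methyl ester hydrochloride | C[C@H](N)C(=O)OC.Cl | starting material
2 | methyl 2-diazopropanoate | CC(=[N+]=[N-])C(=O)OC | intermediate
3 | 2-methylcyclopent-2-en-1-one | CC1=CCCC1=O | starting material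
4 | methyl (1R)-1,3-dimethyl-2-oxocyclohex-3-ene-1-carboxylate | COC(=O)[C@]1(C)CCC=C(C)C1=O | intermediate
5 | methyl (1R)-1,3-dimethyl-2,5-dioxocyclohex-3-ene-1-carboxylate | COC(=O)[C@]1(C)CC(=O)C=C(C)C1=O | intermediate
6 | methyl (7R)-7,9-dimethyl-8-oxo-1,4-dioxaspiro[4.5]dec-9-ene-7-carboxylate | COC(=O)[C@]1(C)CC2(OCCO2)C=C(C)C1=O | intermediate
7 | (2Z)-3-methylpent-2-en-4-yn-1-ol | C#C/C(C)=C\CO | starting material
8 | dilithium salt of 7 (lithium acetylide, lithium alkoxide) | [Li]C#C/C(C)=C\CO[Li] | intermediate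
9 | methyl (7R,8S)-8-hydroxy-8-[(3Z)-5-hydroxy-3-methylpent-3-en-1-yn-1-yl]-7,9-dimethyl-1,4-dioxaspiro[4.5]dec-9-ene-7-carboxylate | COC(=O)[C@]1(C)CC2(OCCO2)C=C(C)[C@]1(O)C#C/C(C)=C\CO | intermediate
10 | (2Z,4E)-5-[(7S,8R)-8-hydroxy-7-(hydroxymethyl)-7,9-dimethyl-1,4-dioxaspiro[4.5]dec-9-en-8-yl]-3-methylpenta-2,4-dien-1-ol | OC[C@]1(C)CC2(OCCO2)C=C(C)[C@]1(O)/C=C/C(C)=C\CO | intermediate
11 | (2Z,4E)-5-[(7S,8R)-8-hydroxy-7-(hydroxymethyl)-7,9-dimethyl-1,4-dioxaspiro[4.5]dec-9-en-8-yl]-3-methylpenta-2,4-dienal | OC[C@]1(C)CC2(OCCO2)C=C(C)[C@]1(O)/C=C/C(C)=C\C=O | intermediate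
12 | methyl acetoacetate (methyl 3-oxobutanoate) | CC(=O)CC(=O)OC | starting material
13 | methyl bromoacetate | COC(=O)CBr | starting material
14 | bromo(2-methoxy-2-oxoethyl)zinc (Reformatsky reagent) | COC(=O)C[Zn]Br | intermediate
15 | dimethyl 3-hydroxy-3-methylpentanedioate | COC(=O)CC(C)(O)CC(=O)OC | intermediate
16 | (3S)-3-hydroxy-5-methoxy-3-methyl-5-oxopentanoic acid | COC(=O)C[C@@](C)(O)CC(=O)O | intermediate
17 | 1-{[(7S,8R)-8-hydroxy-7,9-dimethyl-8-[(1E,3Z)-3-methyl-5-oxopenta-1,3-dien-1-yl]-1,4-dioxaspiro[4.5]dec-9-en-7-yl]methyl} 5-methyl (3R)-3-hydroxy-3-methylpentanedioate | COC(=O)C[C@@](C)(O)CC(=O)OC[C@]1(C)CC2(OCCO2)C=C(C)[C@]1(O)/C=C/C(C)=C\C=O | intermediate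
18 | (2Z,4E)-5-[(7S,8R)-8-hydroxy-7-({[(3R)-3-hydroxy-5-methoxy-3-methyl-5-oxopentanoyl]oxy}methyl)-7,9-dimethyl-1,4-dioxaspiro[4.5]dec-9-en-8-yl]-3-methylpenta-2,4-dienoic acid | COC(=O)C[C@@](C)(O)CC(=O)OC[C@]1(C)CC2(OCCO2)C=C(C)[C@]1(O)/C=C/C(C)=C\C(=O)O | intermediate
19 | (2Z,4E)-5-[(1R,6S)-1-hydroxy-6-({[(3R)-3-hydroxy-5-methoxy-3-methyl-5-oxopentanoyl]oxy}methyl)-2,6-dimethyl-4-oxocyclohex-2-en-1-yl]-3-methylpenta-2,4-dienoic acid | COC(=O)C[C@@](C)(O)CC(=O)OC[C@]1(C)CC(=O)C=C(C)[C@]1(O)/C=C/C(C)=C\C(=O)O | target

**Totals and risks**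

Total step count: 11. Longest linear sequence: 9 steps (1 → 2 → 4 → 5 → 6 → 9 → 10 → 11 → 17 → 19); the glutarate arm (12 + 13 → 15 → 16) joins at step 10.

Step 2, the new reaction, is the most uncertain. The diazo ester may add in a conjugate sense to the activated enone (cyclopropane or pyrazoline), the alkenyl carbon may migrate in part, and the sense and level of enantioselection are unknown until the first run. The fallback uses known chemistry and sets out from 2 and 3. Achiral activation with BF3·OEt2 in CH2Cl2 at −78 °C, the established Lewis acid-promoted homologation of ketones with diazoesters and with saturated-side migration for cycloalkenones, gives racemic methyl 1,3-dimethyl-2-oxocyclohex-3-ene-1-carboxylate F1. Its enantiomers are separated by preparative chromatography on an amylose tris(3,5-dimethylphenylcarbamate) stationary phase. The (R)-enantiomer is 4, where the route is rejoined.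

Step 5 may give the wrong C8 (C1′) epimer if the cerium chelate is not formed and the ester sits pseudo-axial, because the acetylide would then enter cis to the methyl group. The fallback changes the control element to a metal alkoxide and sets out from 6. LiAlH4 in THF reduces ketone and ester to the C8-epimeric diols (7S)-7-(hydroxymethyl)-7,9-dimethyl-1,4-dioxaspiro[4.5]dec-9-en-8-ol F2. MnO2 re-oxidises only the secondary allylic alcohol to (7S)-7-(hydroxymethyl)-7,9-dimethyl-1,4-dioxaspiro[4.5]dec-9-en-8-one F3. Deprotonation with i-PrMgCl forms a six-membered magnesium alkoxide–ketone chelate that again places the methyl group pseudo-axial, and addition of 8 anti to it gives (7S,8S)-7-(hydroxymethyl)-8-[(3Z)-5-hydroxy-3-methylpent-3-en-1-yn-1-yl]-7,9-dimethyl-1,4-dioxaspiro[4.5]dec-9-en-8-ol F4. LiAlH4 trans-reduction of the alkyne then delivers 10, where the route is rejoined.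

Step 9 is the third risk: the enantiomeric excess of the esterase hydrolysis of this small diester varies with enzyme batch and conditions and must be measured. The fallback replaces desymmetrisation by classical resolution and sets out from 15. Half-saponification with LiOH (1.0 equiv) in MeOH/H2O gives racemic 3-hydroxy-5-methoxy-3-methyl-5-oxopentanoic acid F5. Fractional crystallisation with 1-phenylethylamine (whichever enantiomer makes the salt of the (S)-acid the less soluble one) gives 1-phenylethylammonium (3S)-3-hydroxy-5-methoxy-3-methyl-5-oxopentanoate F6. Acidification and extraction release 16, where the route is rejoined.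

**Further compounds**
F1 | step 2 | racemic methyl 1,3-dimethyl-2-oxocyclohex-3-ene-1-carboxylate | COC(=O)C1(C)CCC=C(C)C1=O
F2 | step 5 | (7S)-7-(hydroxymethyl)-7,9-dimethyl-1,4-dioxaspiro[4.5]dec-9-en-8-ol (C8 epimers) | OC[C@]1(C)CC2(OCCO2)C=C(C)C1O
F3 | step 5 | (7S)-7-(hydroxymethyl)-7,9-dimethyl-1,4-dioxaspiro[4.5]dec-9-en-8-one | OC[C@]1(C)CC2(OCCO2)C=C(C)C1=O
F4 | step 5 | (7S,8S)-7-(hydroxymethyl)-8-[(3Z)-5-hydroxy-3-methylpent-3-en-1-yn-1-yl]-7,9-dimethyl-1,4-dioxaspiro[4.5]dec-9-en-8-ol | OC[C@]1(C)CC2(OCCO2)C=C(C)[C@]1(O)C#C/C(C)=C\CO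
F5 | step 9 | racemic 3-hydroxy-5-methoxy-3-methyl-5-oxopentanoic acid | COC(=O)CC(C)(O)CC(=O)O
F6 | step 9 | 1-phenylethylammonium (3S)-3-hydroxy-5-methoxy-3-methyl-5-oxopentanoate (the structure does not show the hand of the amine) | COC(=O)C[C@@](C)(O)CC(=O)[O-].CC([NH3+])c1ccccc1
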